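**Plan**
- Retrosynthesis: first the sulfate S–O bond and all benzyl-type O–C bonds are cut, then C2–C3 of flavanone ring C, then the diazo group on C3, then C3–C8'' (Pd α-arylation). This leaves a phloroacetophenone tris-ether (3) and an 8-bromoluteolin derivative (12).
- Forward: 3 is made in one step and 12 in four steps from luteolin, whose three rings are bought. C3–C8'' is joined (step 6), C3 is diazotised (step 7), and ring C closes last by a Rh(II)-carbene 1,6 C–H insertion (step 8). The 7''-OH is then freed and sulfated, and all benzyl-type groups are hydrogenolysed.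
- Enabling feature: C2 is a benzylic CH2 between O1 and the 4-oxygenated B ring, so its C–H is hydridic, and it lies 1,6 to C3. C3 sits between the C4 ketone and C8'' of the flavone and can therefore carry a diazo group. The 4-(benzyloxy)benzyl ether on ring A is both protecting group and the future C2 plus B ring.
- Stereochemistry: C2 (R) comes from the chiral Rh(II) carboxylate, which picks one of the two enantiotopic benzylic hydrogens. C3 (S) comes from base equilibration to the trans, diequatorial chromanone.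

Key step: step 8

Remark 1: the sulfate is written as the free hydrogen sulfate, as in the target SMILES; 20 and 21 would be handled as sodium or ammonium salts and protonated on an H+ resin only at the end, and these salts carry no numbers of their own.
Remark 2: the sense of induction of a chiral Rh(II) carboxylate cannot be predicted safely for this substrate; the route is written for Rh2(S-PTTL)4 on the assumption that it delivers 2R, and Rh2(R-PTTL)4 would be used if the sense is the opposite.

**Route**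

Step 1
Reactants: 1 2',4',6'-trihydroxyacetophenone; 2 4-(benzyloxy)benzyl chloride (3.3 equiv)
Product: 3 2',4',6'-tris[(4-benzyloxybenzyl)oxy]acetophenone
Conditions: K2CO3, KI (cat.), DMF, 70 °C
Reagents that add atoms: 4-(benzyloxy)benzyl chloride (2), ClCc1ccc(OCc2ccccc2)cc1
Why: Williamson etherification of all three phenols; carbonate in warm DMF should also alkylate the hydrogen-bonded ortho hydroxyls, as in per-benzylation of phloroacetophenone.

Step 2
Reactants: 4 luteolin; 5 dichlorodiphenylmethane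
Product: 6 3',4'-O-(diphenylmethylene)luteolin
Conditions: Ph2CCl2 (1.5 equiv), Ph2O, 175 °C
Reagents that add atoms: dichlorodiphenylmethane (5), ClC(Cl)(c1ccccc1)c1ccccc1
Why: Catechol-selective ketalisation; only the vicinal 3',4'-diol can close the five-membered benzodioxole, so 5-OH and 7-OH should stay free.

Step 3
Reactants: 6 3',4'-O-(diphenylmethylene)luteolin; 7 chlorotriisopropylsilane
Product: 8 3',4'-O-(diphenylmethylene)-7-O-(triisopropylsilyl)luteolin
Conditions: TIPSCl (1.1 equiv), imidazole, DMF, 0 °C to rt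
Reagents that add atoms: chlorotriisopropylsilane (7), CC(C)[Si](Cl)(C(C)C)C(C)C
Why: Silylation of the acidic, unhindered 7-OH; the 5-OH is held in a hydrogen bond to C4=O and should not react.

Step 4
Reactants: 8 3',4'-O-(diphenylmethylene)-7-O-(triisopropylsilyl)luteolin; 9 benzyl alcohol
Product: 10 5-O-benzyl-3',4'-O-(diphenylmethylene)-7-O-(triisopropylsilyl)luteolin
Conditions: BnOH, PPh3, DIAD, THF, 0 °C to rt
Reagents that add atoms: benzyl alcohol (9), OCc1ccccc1
Why: Mitsunobu etherification of the chelated, salicyl-type 5-OH, which is acidic enough to serve as the Mitsunobu acid; the neutral conditions should spare the aryl silyl ether that a hot carbonate alkylation would endanger.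

Step 5
Reactants: 10 5-O-benzyl-3',4'-O-(diphenylmethylene)-7-O-(triisopropylsilyl)luteolin; 11 N-bromosuccinimide
Product: 12 8-bromo-5-O-benzyl-3',4'-O-(diphenylmethylene)-7-O-(triisopropylsilyl)luteolin
Conditions: NBS (1.05 equiv), DMF, 0 °C to rt, dark
Reagents that add atoms: N-bromosuccinimide (11), O=C1CCC(=O)N1Br
Why: Electrophilic aromatic bromination; in 5,7-dioxygenated flavones without a free 5-OH, C8 (ortho to 7-O and O1, para to 5-O, less hindered than C6) is the most nucleophilic carbon, and the B ring is deactivated by its bond to C2 of the pyranone.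

Step 6
Reactants: 3 2',4',6'-tris[(4-benzyloxybenzyl)oxy]acetophenone; 12 8-bromo-5-O-benzyl-3',4'-O-(diphenylmethylene)-7-O-(triisopropylsilyl)luteolin
Product: 13 deoxybenzoin, 1-{2,4,6-tris[(4-benzyloxybenzyl)oxy]phenyl}-2-(protected luteolin-8-yl)ethanone
Conditions: Pd2(dba)3 (2.5 mol %), XPhos (10 mol %), K3PO4, toluene, 100 °C
Reagents that add atoms: none
Why: Pd-catalysed α-arylation of a methyl ketone (Buchwald–Hartwig type); the bulky biaryl phosphine should allow coupling of the di-ortho-substituted bromide, and the reaction should stop at mono-arylation because the product is held as its more stabilised, hindered enolate.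

Step 7
Reactants: 13 deoxybenzoin; 14 4-acetamidobenzenesulfonyl azide (p-ABSA)
Product: 15 α-aryl-α-diazo ketone (diazo group on the carbon between the ring-A carbonyl and C8'' of the flavone)
Conditions: p-ABSA (1.5 equiv), DBU (2 equiv), MeCN/THF, 0 °C to rt
Reagents that add atoms: 4-acetamidobenzenesulfonyl azide (14), CC(=O)Nc1ccc(cc1)S(=O)(=O)N=[N+]=[N-]
Why: Regitz diazo transfer onto the methylene of a deoxybenzoin, which is activated by both the aryl and the aroyl group.

Step 8
Reactants: 15 α-aryl-α-diazo ketone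
Product: 17 (2R,3S)-trans-chromanone (protected naringenin-(3→8'')-luteolin with 7''-O-TIPS), via cis-chromanone 16 (not isolated)
Conditions: Rh2(S-PTTL)4 (2 mol %), CH2Cl2 (0.005 M, slow addition), 4 Å MS, −40 to 0 °C; then DBU (0.1 equiv), 0 °C, AcOH quench
Reagents that add atoms: none
Why: Rh(II) expels N2 from 15 to give an electrophilic rhodium carbene at C3, which inserts into the benzylic C–H of an ortho O–CH2Ar ether through a three-centre, hydride-transfer-like transition state, so that the C2–C3 and C3–H bonds form in one event. The closest known reaction type is the Rh(II)-carboxylate-catalysed intramolecular 1,6 C–H insertion of 2-(benzyloxy)aryl α-diazo ketones to cis-2,3-disubstituted chroman-4-ones, together with the enantioselective insertion of aryl diazo compounds into benzylic ether C–H bonds. Ring C closes in the 1,6-insertion mode (six-membered ring C3–C4–C4a–C8a–O1–C2). C2 is set by the chiral phthaloyl-tert-leucinate ligand sphere, which selects one of the two enantiotopic benzylic hydrogens; C3 is expected to form cis first and is then equilibrated by catalytic DBU through the enol to the trans, diequatorial (2R,3S) isomer under relay from C2. The step needs chemoselectivity for this C–H over other carbene outlets: the two ortho ethers of ring A are identical so either gives 17, the 7''-O-silyl group has no C–H next to oxygen so no five-ring insertion is possible on the flavone side, the 5''-O-benzyl group is para to C8'' and out of reach, and the 4-benzyloxy donor makes the target C–H the most hydridic one in the molecule. Slow addition at low temperature and high dilution should suppress oxonium-ylide and bimolecular pathways, and the brief, catalytic base treatment should avoid opening of ring C.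

Step 9
Reactants: 17 (2R,3S)-trans-chromanone with 7''-O-TIPS
Product: 18 (2R,3S)-trans-chromanone with free 7''-OH
Conditions: TBAF, AcOH (1:1), THF, 0 °C
Reagents that add atoms: none
Why: Fluoride cleavage of the aryl silyl ether; acetic acid buffering should prevent base-induced opening of ring C, and the benzyl-type ethers and the ketal are inert.

Step 10
Reactants: 18 (2R,3S)-trans-chromanone with free 7''-OH; 19 sulfur trioxide–pyridine complex
Product: 20 protected biflavonoid 7''-O-hydrogen sulfate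
Conditions: SO3·pyridine (5 equiv), pyridine, 40 °C; aq. NaHCO3 work-up (Na salt)
Reagents that add atoms: sulfur trioxide–pyridine complex (19), [O-]S(=O)(=O)[n+]1ccccc1
Why: O-sulfation of the only free phenol with SO3·pyridine, the standard preparation of aryl sulfate monoesters; removing pyridine in the work-up keeps it from inhibiting the hydrogenolysis that follows.

Step 11
Reactants: 20 protected biflavonoid 7''-O-hydrogen sulfate
Product: 21 target, (2R,3S)-naringenin-(3→8'')-luteolin 7''-O-sulfate
Conditions: H2 (1 atm), Pd(OH)2/C, THF/MeOH, rt; then Dowex 50W (H+), 0 °C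
Reagents that add atoms: none
Why: Catalytic hydrogenolysis should cleave the two benzyl ethers, both 4-(benzyloxy)benzyl ethers and the diphenylmethylene ketal in one operation, while aryl sulfate monoester salts, the flavone double bond and the C2–O1 bond of the flavanone are expected to survive neutral conditions at 1 atm.

**Compound list**
1 | 2',4',6'-trihydroxyacetophenone | CC(=O)c1c(O)cc(O)cc1O | starting material
2 | 4-(benzyloxy)benzyl chloride | ClCc1ccc(OCc2ccccc2)cc1 | starting material
3 | 2',4',6'-tris[(4-benzyloxybenzyl)oxy]acetophenone | CC(=O)c1c(OCc2ccc(OCc3ccccc3)cc2)cc(OCc2ccc(OCc3ccccc3)cc2)cc1OCc1ccc(OCc2ccccc2)cc1 | intermediate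
4 | luteolin | O=c1cc(-c2ccc(O)c(O)c2)oc2cc(O)cc(O)c12 | starting material
5 | dichlorodiphenylmethane | ClC(Cl)(c1ccccc1)c1ccccc1 | starting material
6 | 3',4'-O-(diphenylmethylene)luteolin, i.e. 2-(2,2-diphenyl-1,3-benzodioxol-5-yl)-5,7-dihydroxychromen-4-one | O=c1cc(-c2ccc3OC(c4ccccc4)(c4ccccc4)Oc3c2)oc2cc(O)cc(O)c12 | intermediate
7 | chlorotriisopropylsilane | CC(C)[Si](Cl)(C(C)C)C(C)C | starting material
8 | 3',4'-O-(diphenylmethylene)-7-O-(triisopropylsilyl)luteolin | O=c1cc(-c2ccc3OC(c4ccccc4)(c4ccccc4)Oc3c2)oc2cc(O[Si](C(C)C)(C(C)C)C(C)C)cc(O)c12 | intermediate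
9 | benzyl alcohol | OCc1ccccc1 | starting material
10 | 5-O-benzyl-3',4'-O-(diphenylmethylene)-7-O-(triisopropylsilyl)luteolin | O=c1cc(-c2ccc3OC(c4ccccc4)(c4ccccc4)Oc3c2)oc2cc(O[Si](C(C)C)(C(C)C)C(C)C)cc(OCc3ccccc3)c12 | intermediate
11 | N-bromosuccinimide | O=C1CCC(=O)N1Br | starting material
12 | 8-bromo-5-O-benzyl-3',4'-O-(diphenylmethylene)-7-O-(triisopropylsilyl)luteolin | O=c1cc(-c2ccc3OC(c4ccccc4)(c4ccccc4)Oc3c2)oc2c(Br)c(O[Si](C(C)C)(C(C)C)C(C)C)cc(OCc3ccccc3)c12 | intermediate
13 | deoxybenzoin: 1-{2,4,6-tris[(4-benzyloxybenzyl)oxy]phenyl}-2-[5-benzyloxy-2-(2,2-diphenyl-1,3-benzodioxol-5-yl)-4-oxo-7-(triisopropylsilyloxy)chromen-8-yl]ethanone | O=C(Cc1c(O[Si](C(C)C)(C(C)C)C(C)C)cc(OCc2ccccc2)c2c(=O)cc(-c3ccc4OC(c5ccccc5)(c5ccccc5)Oc4c3)oc12)c1c(OCc2ccc(OCc3ccccc3)cc2)cc(OCc2ccc(OCc3ccccc3)cc2)cc1OCc1ccc(OCc2ccccc2)cc1 | intermediate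
14 | 4-acetamidobenzenesulfonyl azide (p-ABSA) | CC(=O)Nc1ccc(cc1)S(=O)(=O)N=[N+]=[N-] | starting material
15 | 2-diazo derivative of 13 (diazo on the carbon between the ketone and C8'' of the flavone) | O=C(C(=[N+]=[N-])c1c(O[Si](C(C)C)(C(C)C)C(C)C)cc(OCc2ccccc2)c2c(=O)cc(-c3ccc4OC(c5ccccc5)(c5ccccc5)Oc4c3)oc12)c1c(OCc2ccc(OCc3ccccc3)cc2)cc(OCc2ccc(OCc3ccccc3)cc2)cc1OCc1ccc(OCc2ccccc2)cc1 | intermediate
16 | cis-(2R,3R)-chromanone, the C3 epimer of 17 | O=C1c2c(OCc3ccc(OCc4ccccc4)cc3)cc(OCc3ccc(OCc4ccccc4)cc3)cc2O[C@@H](c2ccc(OCc3ccccc3)cc2)[C@H]1c1c(O[Si](C(C)C)(C(C)C)C(C)C)cc(OCc2ccccc2)c2c(=O)cc(-c3ccc4OC(c5ccccc5)(c5ccccc5)Oc4c3)oc12 | intermediate (not isolated)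
17 | (2R,3S)-trans-chromanone: 4'-O-benzyl-5,7-bis-O-(4-benzyloxybenzyl)naringenin linked C3→C8'' to 5''-O-benzyl-3''',4'''-O-(diphenylmethylene)-7''-O-(triisopropylsilyl)luteolin | O=C1c2c(OCc3ccc(OCc4ccccc4)cc3)cc(OCc3ccc(OCc4ccccc4)cc3)cc2O[C@@H](c2ccc(OCc3ccccc3)cc2)[C@@H]1c1c(O[Si](C(C)C)(C(C)C)C(C)C)cc(OCc2ccccc2)c2c(=O)cc(-c3ccc4OC(c5ccccc5)(c5ccccc5)Oc4c3)oc12 | intermediate
18 | 7''-hydroxy compound: 17 without the silyl group | O=C1c2c(OCc3ccc(OCc4ccccc4)cc3)cc(OCc3ccc(OCc4ccccc4)cc3)cc2O[C@@H](c2ccc(OCc3ccccc3)cc2)[C@@H]1c1c(O)cc(OCc2ccccc2)c2c(=O)cc(-c3ccc4OC(c5ccccc5)(c5ccccc5)Oc4c3)oc12 | intermediate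
19 | sulfur trioxide–pyridine complex | [O-]S(=O)(=O)[n+]1ccccc1 | starting material
20 | 7''-O-hydrogen sulfate of 18 (handled as Na salt) | O=C1c2c(OCc3ccc(OCc4ccccc4)cc3)cc(OCc3ccc(OCc4ccccc4)cc3)cc2O[C@@H](c2ccc(OCc3ccccc3)cc2)[C@@H]1c1c(OS(=O)(=O)O)cc(OCc2ccccc2)c2c(=O)cc(-c3ccc4OC(c5ccccc5)(c5ccccc5)Oc4c3)oc12 | intermediate
21 | (2R,3S)-naringenin-(3→8'')-luteolin 7''-O-hydrogen sulfate | O=C1c2c(O)cc(O)cc2O[C@@H](c2ccc(O)cc2)[C@@H]1c1c(OS(=O)(=O)O)cc(O)c2c(=O)cc(-c3ccc(O)c(O)c3)oc12 | target

**Totals and risks**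
Total step count: 11. Longest linear sequence: 10 steps (luteolin 4 to 21, steps 2 to 11).

Steps most likely to fail:

1. Step 8. The rhodium carbene may be diverted, by attack of an ortho ether oxygen to an oxonium ylide followed by a 1,2-shift, or by hydride transfer without ring closure. The catalyst may also discriminate the two benzylic hydrogens poorly, so that enantiopurity is low. Fallback: ring C is closed through O1–C2 by the classical deoxybenzoin–aldehyde condensation. Setting out from 13, one ortho 4-(benzyloxy)benzyl ether is removed under chelation control with MgBr2·OEt2 (toluene/Et2O, rt) to give the 2'-hydroxy-deoxybenzoin F1. Condensation with 4-(benzyloxy)benzaldehyde (piperidine/AcOH cat., toluene, 80 °C) should give the α-aryl-2'-hydroxychalcone F2, which closes in the same flask by oxa-Michael addition to the racemic trans-chromanone, that is 17 together with its (2S,3R)-enantiomer F3. Preparative chromatography on a chiral stationary phase then gives 17, where the fallback comes back to the route.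

2. Step 6. Oxidative addition and reductive elimination at the doubly ortho-substituted C8 may be slow, with competing hydrodebromination, and the silyl ether or the pyranone ring may erode under hot basic conditions. Fallback: the C3–C8'' bond is made at the diazo oxidation level, at room temperature and without a ketone enolate, which also bypasses step 7. Setting out from 3, trifluoroacetylation (LiHMDS, CF3CO2CH2CF3, THF, −78 °C) gives the trifluoromethyl 1,3-diketone F4, and detrifluoroacetylative diazo transfer (MsN3, Et3N, H2O, MeCN) gives the terminal diazo ketone F5. Setting out from 10, iodination with NIS (cat. TFA, MeCN) gives the 8-iodide F6. Pd-catalysed C–H arylation of the acyl diazomethane F5 with F6 (Pd(PPh3)4, Ag2CO3, Et3N, toluene, rt) should give 15, where the fallback comes back to the route.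

3. Step 11. Cleavage of the eight benzylic C–O bonds may be incomplete, or reduction may go too far, by hydrogenolytic opening of ring C at the benzylic C2–O1 bond or saturation of the flavone C2''=C3'' bond. The sulfate may also be lost on acidification. Fallback: a hydrogen-free end game with a protected sulfate. Setting out from 18, 2,2,2-trichloroethyl chlorosulfate (Et3N, DMAP, THF) gives the neutral trichloroethyl sulfate diester F7. BCl3 with pentamethylbenzene (CH2Cl2, −78 °C) should remove all benzyl-type ethers and the ketal to give the hexaphenol trichloroethyl sulfate F8. Zn/HCO2NH4 (MeOH, rt) then unmasks the sulfate and comes back to the route at 21, as the ammonium salt, which is protonated as in step 11.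

Further compounds
F1 | step 8 | 2'-hydroxy-deoxybenzoin (13 with one ortho 4-benzyloxybenzyl ether cleaved) | O=C(Cc1c(O[Si](C(C)C)(C(C)C)C(C)C)cc(OCc2ccccc2)c2c(=O)cc(-c3ccc4OC(c5ccccc5)(c5ccccc5)Oc4c3)oc12)c1c(O)cc(OCc2ccc(OCc3ccccc3)cc2)cc1OCc1ccc(OCc2ccccc2)cc1
F2 | step 8 | α-aryl-2'-hydroxychalcone from F1 and 4-(benzyloxy)benzaldehyde (alkene geometry open) | O=C(C(=Cc1ccc(OCc2ccccc2)cc1)c1c(O[Si](C(C)C)(C(C)C)C(C)C)cc(OCc2ccccc2)c2c(=O)cc(-c3ccc4OC(c5ccccc5)(c5ccccc5)Oc4c3)oc12)c1c(O)cc(OCc2ccc(OCc3ccccc3)cc2)cc1OCc1ccc(OCc2ccccc2)cc1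
F3 | step 8 | (2S,3R)-enantiomer of 17 | O=C1c2c(OCc3ccc(OCc4ccccc4)cc3)cc(OCc3ccc(OCc4ccccc4)cc3)cc2O[C@H](c2ccc(OCc3ccccc3)cc2)[C@H]1c1c(O[Si](C(C)C)(C(C)C)C(C)C)cc(OCc2ccccc2)c2c(=O)cc(-c3ccc4OC(c5ccccc5)(c5ccccc5)Oc4c3)oc12
F4 | step 6 | 4,4,4-trifluoro-1-{2,4,6-tris[(4-benzyloxybenzyl)oxy]phenyl}butane-1,3-dione | O=C(CC(=O)C(F)(F)F)c1c(OCc2ccc(OCc3ccccc3)cc2)cc(OCc2ccc(OCc3ccccc3)cc2)cc1OCc1ccc(OCc2ccccc2)cc1
F5 | step 6 | 2-diazo-1-{2,4,6-tris[(4-benzyloxybenzyl)oxy]phenyl}ethanone | [N-]=[N+]=CC(=O)c1c(OCc2ccc(OCc3ccccc3)cc2)cc(OCc2ccc(OCc3ccccc3)cc2)cc1OCc1ccc(OCc2ccccc2)cc1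
F6 | step 6 | 8-iodo-5-O-benzyl-3',4'-O-(diphenylmethylene)-7-O-(triisopropylsilyl)luteolin | O=c1cc(-c2ccc3OC(c4ccccc4)(c4ccccc4)Oc3c2)oc2c(I)c(O[Si](C(C)C)(C(C)C)C(C)C)cc(OCc3ccccc3)c12
F7 | step 11 | 7''-O-(2,2,2-trichloroethoxysulfonyl) derivative of 18 | O=C1c2c(OCc3ccc(OCc4ccccc4)cc3)cc(OCc3ccc(OCc4ccccc4)cc3)cc2O[C@@H](c2ccc(OCc3ccccc3)cc2)[C@@H]1c1c(OS(=O)(=O)OCC(Cl)(Cl)Cl)cc(OCc2ccccc2)c2c(=O)cc(-c3ccc4OC(c5ccccc5)(c5ccccc5)Oc4c3)oc12
F8 | step 11 | 2,2,2-trichloroethyl ester of 21 (all phenols free) | O=C1c2c(O)cc(O)cc2O[C@@H](c2ccc(O)cc2)[C@@H]1c1c(OS(=O)(=O)OCC(Cl)(Cl)Cl)cc(O)c2c(=O)cc(-c3ccc(O)c(O)c3)oc12
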